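**Plan**
- Retrosynthetic cuts, in order: the C4–O diaryl ether bond (to 2-bromo-1,4-naphthoquinone), the C4–OH bond (back to a 4-unsubstituted 1-naphthol), the C2–C3 bond of ring A, the C(=O)–CH2 bond of the keto ester, the aryl–alkyne bond and the propargyl–allyl bond.
- Enabling feature: in ring A, C1 with its hydroxyl and C2 with its methyl ester are the enol form of a benzoylacetate. C3 (carrying the prenyl group) and C4 are the two carbons of an alkyne ortho to that keto ester on the benzo ring, so making C2–C3 alone closes ring A.
- Forward: prenyl bromide and trimethylsilylacetylene give the skipped enyne, which is joined to methyl 2-iodobenzoate and extended by a Claisen condensation. Gold then closes ring A (the only ring made; the benzo ring and the quinone are bought), the naphthol is oxygenated at C4, and the C4 oxygen is arylated last.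
- Stereochemistry: none to set; the target has no stereocentre and its alkene carries two identical methyl groups.

Key step: step 4

Remark on the chemistry: prenyl means 3-methylbut-2-en-1-yl; ring A is numbered C1 (OH), C2 (CO2Me), C3 (prenyl), C4 (aryloxy); hydroquinone 11 is assumed to be air-sensitive and is handled under argon from its formation onward.

**Step 1**
Reactants: 1 trimethylsilylacetylene; 2 prenyl bromide (1-bromo-3-methylbut-2-ene)
Product: 4 trimethyl(5-methylhex-4-en-1-yn-1-yl)silane, via (trimethylsilylethynyl)magnesium bromide 3 (not isolated)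
Conditions: EtMgBr, THF, 0 °C → rt; then CuBr·SMe2 (5 mol%), 2, 0 °C → rt
Reagents that add atoms: none
Why: Copper-catalysed cross-coupling of an alkynyl Grignard reagent with an allylic bromide: EtMgBr deprotonates 1 to 3, whose alkynylcopper form displaces bromide at the unhindered primary carbon of 2 (SN2 rather than SN2' at the fully substituted terminus), while the silyl group blocks the other alkyne terminus and makes 4 heavy enough to isolate by distillation.

**Step 2**
Reactants: 4 trimethyl(5-methylhex-4-en-1-yn-1-yl)silane; 5 methyl 2-iodobenzoate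
Product: 7 methyl 2-(5-methylhex-4-en-1-yn-1-yl)benzoate, via 5-methylhex-4-en-1-yne 6 (not isolated)
Conditions: CsF, PdCl2(PPh3)2 (3 mol%), CuI (6 mol%), PPh3 (6 mol%), Et3N, PEG 200, H2O, 40 °C
Reagents that add atoms: none
Why: Sonogashira coupling with in situ fluoride desilylation: CsF releases the volatile terminal alkyne 6 only in the flask, where its copper acetylide transmetalates to the arylpalladium formed from the ester-activated iodide 5, and the weakly basic amine/fluoride medium should neither cleave the methyl ester nor isomerise the 1,4-enyne.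

**Step 3**
Reactants: 7 methyl 2-(5-methylhex-4-en-1-yn-1-yl)benzoate
Product: 8 methyl 3-[2-(5-methylhex-4-en-1-yn-1-yl)phenyl]-3-oxopropanoate
Conditions: MeOAc, LiN(SiMe3)2 (excess), THF, −78 → −20 °C; AcOH quench at −78 °C
Reagents that add atoms: methyl acetate, COC(C)=O
Why: Crossed Claisen condensation: the lithium enolate of methyl acetate acylates the aryl ester and the product is stored at once as its stabilised enolate (hence the excess base), while at low temperature the hindered silylamide should not deprotonate the propargylic/allylic CH2 nor let the product enolate add to the alkyne before the acidic quench.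

**Step 4**
Reactants: 8 methyl 3-[2-(5-methylhex-4-en-1-yn-1-yl)phenyl]-3-oxopropanoate
Product: 9 methyl 1-hydroxy-3-(3-methylbut-2-en-1-yl)-2-naphthoate
Conditions: Ph3PAuNTf2 (5 mol%), CH2Cl2, rt
Reagents that add atoms: none
Why: Ph3PAuNTf2 supplies cationic monovalent gold, which binds the aryl alkyne of 8; the hydrogen-bonded enol of the β-keto ester adds through its α-carbon (C2) anti to gold at the alkyne carbon remote from the arene (C3), and proton transfer from C2 to the C4–gold bond (protodeauration) with enolisation of the C1 ketone gives the aromatic naphthol 9. The closest known reaction type is the gold-catalysed Conia-ene carbocyclisation of β-keto esters onto alkynes, in its benzannulating form known for 2-alkynylaryl β-dicarbonyl compounds and aryl silyl enol ethers under base or π-acid catalysis. Ring A closes in the 6-endo-dig mode by formation of the single bond C2–C3. No stereocentre is created. The step needs carbon attack rather than carbonyl-oxygen attack and 6-endo rather than 5-exo closure: the exo path would give a strained alkylidene-indanone and the distal carbon is the vinylogous acceptor position of the ortho-acyl aryl alkyne, while oxygen attack leads to a benzopyrylium-type aurate that can revert, whereas carbon attack is sealed by aromatisation. The neutral, base-free medium leaves the doubly activated CH2 of the skipped enyne in place, and a 1,4-enyne cannot cycloisomerise without forming a three- or four-membered ring.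

**Step 5**
Reactants: 9 methyl 1-hydroxy-3-(3-methylbut-2-en-1-yl)-2-naphthoate
Product: 11 methyl 1,4-dihydroxy-3-(3-methylbut-2-en-1-yl)-2-naphthoate, via 2-methoxycarbonyl-3-prenyl-1,4-naphthoquinone 10 (not isolated)
Conditions: PhI(OAc)2 (2.2 equiv), MeCN/H2O (2:1), 0 °C; then aq Na2S2O4, EtOAc, rt, Ar
Reagents that add atoms: water, O
Why: Hypervalent-iodine para-oxidation of a 1-naphthol with reductive work-up: ligand exchange at the trivalent iodine reagent and loss of PhI make C4 electrophilic (C2 is blocked by the ester), water adds there, the second equivalent oxidises the resulting hydroquinone to quinone 10, and the dithionite wash returns 10 to hydroquinone 11, while the prenyl alkene should be a poor partner for PhI(OAc)2 at 0 °C.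

**Step 6**
Reactants: 11 methyl 1,4-dihydroxy-3-(3-methylbut-2-en-1-yl)-2-naphthoate; 12 2-bromo-1,4-naphthoquinone
Product: 13 rubioncolin C, methyl 4-[(1,4-dioxo-1,4-dihydronaphthalen-2-yl)oxy]-1-hydroxy-3-(3-methylbut-2-en-1-yl)naphthalene-2-carboxylate
Conditions: K2CO3 (1.1 equiv), degassed DMF, 0 °C → rt, Ar, dark
Reagents that add atoms: none
Why: Addition–elimination (vinylogous acyl substitution) of a phenoxide on a 2-halo-1,4-naphthoquinone: the C1 hydroxyl of 11 is held in a hydrogen bond to the ester and its anion is delocalised into it, so the free and more nucleophilic C4 phenoxide adds to the bromoquinone and bromide leaves, and the ester makes 11 a poor reductant, which should hold back redox exchange with 12 under degassed, mildly basic conditions.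

**Compound list**
1 | trimethylsilylacetylene | C#C[Si](C)(C)C | starting material
2 | prenyl bromide (1-bromo-3-methylbut-2-ene) | CC(C)=CCBr | starting material
3 | (trimethylsilylethynyl)magnesium bromide | C[Si](C)(C)C#C[Mg]Br | intermediate (not isolated)
4 | trimethyl(5-methylhex-4-en-1-yn-1-yl)silane | CC(C)=CCC#C[Si](C)(C)C | intermediate
5 | methyl 2-iodobenzoate | COC(=O)c1ccccc1I | starting material
6 | 5-methylhex-4-en-1-yne | CC(C)=CCC#C | intermediate (not isolated)
7 | methyl 2-(5-methylhex-4-en-1-yn-1-yl)benzoate | COC(=O)c1ccccc1C#CCC=C(C)C | intermediate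
8 | methyl 3-[2-(5-methylhex-4-en-1-yn-1-yl)phenyl]-3-oxopropanoate | COC(=O)CC(=O)c1ccccc1C#CCC=C(C)C | intermediate
9 | methyl 1-hydroxy-3-(3-methylbut-2-en-1-yl)-2-naphthoate | COC(=O)c1c(CC=C(C)C)cc2ccccc2c1O | intermediate
10 | methyl 3-(3-methylbut-2-en-1-yl)-1,4-dioxo-1,4-dihydronaphthalene-2-carboxylate | COC(=O)C1=C(CC=C(C)C)C(=O)c2ccccc2C1=O | intermediate (not isolated)
11 | methyl 1,4-dihydroxy-3-(3-methylbut-2-en-1-yl)-2-naphthoate | COC(=O)c1c(CC=C(C)C)c(O)c2ccccc2c1O | intermediate
12 | 2-bromo-1,4-naphthoquinone | O=C1C=C(Br)C(=O)c2ccccc12 | starting material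
13 | rubioncolin C | COC(=O)c1c(CC=C(C)C)c(OC2=CC(=O)c3ccccc3C2=O)c2ccccc2c1O | target

**Count**
Total step count: 6. Longest linear sequence: 6 steps (1 → 4 → 7 → 8 → 9 → 11 → 13); 5 and 12 are purchased.

**Steps most likely to fail**

Step 4. The ketone oxygen may attack the gold-activated alkyne faster than the enol carbon (leading to an alkylidene isochromene), or closure may take the 5-exo course. The fallback sets out from 8 and comes back at 9. Silylation of 8 (TBSOTf, Et3N, CH2Cl2, 0 °C) gives the silyl enol ether methyl (Z)-3-[(tert-butyldimethylsilyl)oxy]-3-[2-(5-methylhex-4-en-1-yn-1-yl)phenyl]prop-2-enoate F1, in which the oxygen is capped so that only carbon can add. π-Acid-catalysed 6-endo carbocyclisation of aryl silyl enol ethers onto ortho alkynes is established (Ph3PAuNTf2 or PtCl2, toluene) and should give methyl 1-[(tert-butyldimethylsilyl)oxy]-3-(3-methylbut-2-en-1-yl)-2-naphthoate F2. TBAF in THF then frees 9.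

Step 6. Electron transfer between the hydroquinone and the bromoquinone may outrun substitution, the C1 oxygen may be arylated, or oxidised material may cyclise under base to a chromene. The fallback sets out from 11 and comes back at 13; it makes the nucleophile a simple phenol that cannot be oxidised to a quinone.
- The free C4 hydroxyl is silylated selectively (TBSCl, imidazole, DMF) to methyl 4-[(tert-butyldimethylsilyl)oxy]-1-hydroxy-3-(3-methylbut-2-en-1-yl)-2-naphthoate F3.
- The chelated C1 hydroxyl is then forced into a MOM ether (NaH, MOMCl, DMF) to give methyl 4-[(tert-butyldimethylsilyl)oxy]-1-(methoxymethoxy)-3-(3-methylbut-2-en-1-yl)-2-naphthoate F4.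
- TBAF removes the silyl group to give methyl 4-hydroxy-1-(methoxymethoxy)-3-(3-methylbut-2-en-1-yl)-2-naphthoate F5.
- F5 is coupled with 12 (K2CO3, DMF) to methyl 4-[(1,4-dioxo-1,4-dihydronaphthalen-2-yl)oxy]-1-(methoxymethoxy)-3-(3-methylbut-2-en-1-yl)-2-naphthoate F6.
- Brief treatment with TFA in CH2Cl2 at 0 °C and aqueous work-up removes the ester-flanked MOM group to give 13.

Step 5. Ligand exchange at the hydrogen-bonded, ester-deactivated naphthol may be slow enough for the oxidant to consume the prenyl alkene, or oxidation may not stop cleanly at the para-quinone. The fallback sets out from 9 and comes back at 10, introducing the C4 heteroatom by electrophilic substitution instead of oxidation. Azo coupling of 9 with benzenediazonium chloride (aq Na2CO3, pyridine, 0 °C) at the only free position of ring A gives methyl 1-hydroxy-3-(3-methylbut-2-en-1-yl)-4-[(E)-phenyldiazenyl]-2-naphthoate F7. Na2S2O4 cleaves the azo link to methyl 4-amino-1-hydroxy-3-(3-methylbut-2-en-1-yl)-2-naphthoate F8. Mild oxidation of this aminonaphthol (FeCl3, dilute HCl, rt) and hydrolysis of the quinone imine give 10, which the dithionite stage of step 5 reduces to 11.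

**Further compounds**
F1 | step 4 | methyl (Z)-3-[(tert-butyldimethylsilyl)oxy]-3-[2-(5-methylhex-4-en-1-yn-1-yl)phenyl]prop-2-enoate | COC(=O)/C=C(\O[Si](C)(C)C(C)(C)C)c1ccccc1C#CCC=C(C)C
F2 | step 4 | methyl 1-[(tert-butyldimethylsilyl)oxy]-3-(3-methylbut-2-en-1-yl)-2-naphthoate | COC(=O)c1c(CC=C(C)C)cc2ccccc2c1O[Si](C)(C)C(C)(C)C
F3 | step 6 | methyl 4-[(tert-butyldimethylsilyl)oxy]-1-hydroxy-3-(3-methylbut-2-en-1-yl)-2-naphthoate | COC(=O)c1c(CC=C(C)C)c(O[Si](C)(C)C(C)(C)C)c2ccccc2c1O
F4 | step 6 | methyl 4-[(tert-butyldimethylsilyl)oxy]-1-(methoxymethoxy)-3-(3-methylbut-2-en-1-yl)-2-naphthoate | COCOc1c(C(=O)OC)c(CC=C(C)C)c(O[Si](C)(C)C(C)(C)C)c2ccccc12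
F5 | step 6 | methyl 4-hydroxy-1-(methoxymethoxy)-3-(3-methylbut-2-en-1-yl)-2-naphthoate | COCOc1c(C(=O)OC)c(CC=C(C)C)c(O)c2ccccc12
F6 | step 6 | methyl 4-[(1,4-dioxo-1,4-dihydronaphthalen-2-yl)oxy]-1-(methoxymethoxy)-3-(3-methylbut-2-en-1-yl)-2-naphthoate | COCOc1c(C(=O)OC)c(CC=C(C)C)c(OC2=CC(=O)c3ccccc3C2=O)c2ccccc12
F7 | step 5 | methyl 1-hydroxy-3-(3-methylbut-2-en-1-yl)-4-[(E)-phenyldiazenyl]-2-naphthoate | COC(=O)c1c(CC=C(C)C)c(/N=N/c2ccccc2)c2ccccc2c1O
F8 | step 5 | methyl 4-amino-1-hydroxy-3-(3-methylbut-2-en-1-yl)-2-naphthoate | COC(=O)c1c(CC=C(C)C)c(N)c2ccccc2c1O
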